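The route hinges on disconnecting ring C (the benzene ring of the 5,7-dihydroxychroman half) at C6–C(=O) and C5–O. A fluoride-released C5–C6 aryne inserts into the C–O bond of 3-(2,2-dimethylchroman-6-yl)propanoic acid, so one operation installs the C6 ketone and the adjacent C5 hydroxyl. The step exploits the contiguous C5–O/C6–acyl/C7–O array of ring C: the C7 oxygen polarises the aryne, sending the carboxylate to C5 and the acyl group to C6, never to C8. The precursor is a 2,2-dimethylchroman bearing a C5 triflate, a C6 trimethylsilyl group and a C7 methoxymethyl ether, chosen instead of a methyl ether so that final unmasking needs only dilute acid.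

Key step: step 10

Remark: the C7 oxygen is carried as a MOM ether because cleaving a methyl ether beside a ketone already chelated by the C5 hydroxyl would need Lewis acids that endanger both tertiary alkyl aryl ethers. Methyl 3-(4-hydroxyphenyl)propanoate is taken as a commercial starting material, and the target has no stereocentre.

Step 1
Reactants: 1 phloroglucinol; 2 3-methylbut-2-enoic acid
Product: 4 5,7-dihydroxy-2,2-dimethylchroman-4-one, via acylphloroglucinol 3 (not isolated)
Conditions: P2O5, MeSO3H, 70 °C
Reagents that add atoms: none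
Why: Friedel–Crafts acylation of the symmetrical triphenol followed by intramolecular oxa-Michael addition of an ortho hydroxyl to the β,β-dimethyl enone closes the pyranone ring, and the deactivating acyl group prevents a second annulation.

Step 2
Reactants: 4 5,7-dihydroxy-2,2-dimethylchroman-4-one
Product: 5 5-hydroxy-7-(methoxymethoxy)-2,2-dimethylchroman-4-one
Conditions: MOMCl (1.05 equiv), K2CO3, acetone, 0 °C → rt
Reagents that add atoms: chloromethyl methyl ether, COCCl
Why: Williamson-type O-alkylation should occur only at the C7 hydroxyl, because the C5 hydroxyl is held in a hydrogen bond to the C4 ketone and is poorly nucleophilic.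

Step 3
Reactants: 5 5-hydroxy-7-(methoxymethoxy)-2,2-dimethylchroman-4-one
Product: 7 7-(methoxymethoxy)-2,2-dimethylchroman-5-ol, via ethyl aryl carbonate 6 (not isolated)
Conditions: ClCO2Et, Et3N, THF, 0 °C, filter; then NaBH4, H2O, 0 °C → rt
Reagents that add atoms: none
Why: In this ortho-hydroxyl-assisted deoxygenation of an aryl ketone, borohydride reduces the C4 ketone, the carbonate shifts to the benzylic oxygen and is expelled by the C5 phenoxide to give an ortho-quinone methide, and a second hydride adds at C4 to leave the methylene group and the free C5 phenol, all under basic conditions that spare the MOM acetal.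

Step 4
Reactants: 7 7-(methoxymethoxy)-2,2-dimethylchroman-5-ol
Product: 8 7-(methoxymethoxy)-2,2-dimethylchroman-5-yl diethylcarbamate
Conditions: NaH, THF, 0 °C; ClCONEt2, rt
Reagents that add atoms: N,N-diethylcarbamoyl chloride, CCN(CC)C(Cl)=O
Why: O-acylation of the sodium phenoxide gives the aryl O-carbamate, a strong oxygen-based directing group for ortho metalation.

Step 5
Reactants: 8 7-(methoxymethoxy)-2,2-dimethylchroman-5-yl diethylcarbamate
Product: 10 7-(methoxymethoxy)-2,2-dimethyl-6-(trimethylsilyl)chroman-5-yl diethylcarbamate, via C6 aryllithium 9 (not isolated)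
Conditions: s-BuLi, TMEDA, THF, −78 °C; then TMSCl, −78 °C → rt
Reagents that add atoms: chlorotrimethylsilane, C[Si](C)(C)Cl
Why: In this directed ortho metalation C6–H is the only ring hydrogen ortho to the carbamate and is also flanked by the C7 MOM ether, so deprotonation should occur there and not at C8, and the silyl quench at −78 °C precedes any anionic ortho-Fries rearrangement.

Step 6
Reactants: 10 7-(methoxymethoxy)-2,2-dimethyl-6-(trimethylsilyl)chroman-5-yl diethylcarbamate
Product: 11 7-(methoxymethoxy)-2,2-dimethyl-6-(trimethylsilyl)chroman-5-ol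
Conditions: LiAlH4, THF, 0 → 50 °C; Na2SO4·10H2O work-up
Reagents that add atoms: none
Why: Reductive cleavage of the aryl O-carbamate by hydride attack at its carbonyl releases the phenoxide under non-acidic conditions that leave the aryl–silicon bond, the MOM acetal and the chroman ether intact.

Step 7
Reactants: 11 7-(methoxymethoxy)-2,2-dimethyl-6-(trimethylsilyl)chroman-5-ol
Product: 12 7-(methoxymethoxy)-2,2-dimethyl-6-(trimethylsilyl)chroman-5-yl trifluoromethanesulfonate
Conditions: NaH, THF, 0 °C; PhNTf2, rt
Reagents that add atoms: N-phenylbis(trifluoromethanesulfonimide), O=S(=O)(N(c1ccccc1)S(=O)(=O)C(F)(F)F)C(F)(F)F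
Why: O-sulfonylation of the sodium phenoxide with a mild triflyl donor gives the ortho-silylaryl triflate without exposing the MOM acetal to triflic anhydride or acid.

Step 8
Reactants: 13 methyl 3-(4-hydroxyphenyl)propanoate; 14 2-methylbut-3-en-2-ol
Product: 16 methyl 3-(2,2-dimethylchroman-6-yl)propanoate, via ortho-prenylphenol 15 (not isolated)
Conditions: Bi(OTf)3 (5 mol%), 1,2-dichloroethane, 60 °C, slow addition of 14 (1.5 equiv)
Reagents that add atoms: none
Why: Acid-catalysed Friedel–Crafts prenylation ortho to the phenol (para is blocked) followed by Markovnikov hydroalkoxylation of the trisubstituted alkene is the standard tandem chroman annulation of phenols with prenyl cation donors.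

Step 9
Reactants: 16 methyl 3-(2,2-dimethylchroman-6-yl)propanoate
Product: 17 3-(2,2-dimethylchroman-6-yl)propanoic acid
Conditions: LiOH, THF/H2O, rt; then aq. HCl
Reagents that add atoms: water (as hydroxide), O
Why: Saponification of an unhindered methyl ester is reliable and does not affect the chroman ether.

Step 10
Reactants: 12 7-(methoxymethoxy)-2,2-dimethyl-6-(trimethylsilyl)chroman-5-yl trifluoromethanesulfonate; 17 3-(2,2-dimethylchroman-6-yl)propanoic acid
Product: 19 1-[5-hydroxy-7-(methoxymethoxy)-2,2-dimethylchroman-6-yl]-3-(2,2-dimethylchroman-6-yl)propan-1-one, via C5–C6 aryne 18 (not isolated)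
Conditions: CsF (4 equiv), THF, 125 °C, sealed tube; 12 (1.5 equiv)
Reagents that add atoms: none
Why: Fluoride attacks silicon in 12 and the C6 carbanion expels the C5 triflate to give aryne 18; the cesium carboxylate of 17 adds at C5, and the resulting C6 aryl anion attacks the carbonyl of the new aryl ester through a four-membered alkoxide that opens to the ortho-acyl phenoxide, protonated on work-up. The closest known reaction type is the fluoride-triggered insertion of arynes into the C–O bond of carboxylic acids, an intermolecular relative of the anionic ortho-Fries shift, established for 3-methoxybenzyne. No ring is closed and no stereocentre is created. The step needs carboxylate attack at C5 and not C6: the inductively withdrawing C7 oxygen distorts the aryne towards attack at C5 and stabilises negative charge at C6, an effect expected to outweigh the alkyl substituent at C4a. It also needs acyl transfer to outrun protonation of the C6 anion, which the high temperature and the aprotic medium favour. The MOM acetal, both chroman ethers and the saturated chain should be inert to CsF.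

Step 11
Reactants: 19 1-[5-hydroxy-7-(methoxymethoxy)-2,2-dimethylchroman-6-yl]-3-(2,2-dimethylchroman-6-yl)propan-1-one
Product: 20 1-(5,7-dihydroxy-2,2-dimethylchroman-6-yl)-3-(2,2-dimethylchroman-6-yl)propan-1-one
Conditions: 3 M HCl, MeOH, 50 °C
Reagents that add atoms: none
Why: Acid-catalysed acetal solvolysis removes the MOM group ortho to the ketone, while the tertiary alkyl aryl ethers of both chromans, the ketone and the phenols are stable to dilute acid.

Compound list

1 | phloroglucinol | Oc1cc(O)cc(O)c1 | starting material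
2 | 3-methylbut-2-enoic acid | CC(C)=CC(O)=O | starting material
3 | 3-methyl-1-(2,4,6-trihydroxyphenyl)but-2-en-1-one | CC(C)=CC(=O)c1c(O)cc(O)cc1O | intermediate (not isolated)
4 | 5,7-dihydroxy-2,2-dimethylchroman-4-one | CC1(C)CC(=O)c2c(O)cc(O)cc2O1 | intermediate
5 | 5-hydroxy-7-(methoxymethoxy)-2,2-dimethylchroman-4-one | COCOc1cc(O)c2C(=O)CC(C)(C)Oc2c1 | intermediate
6 | ethyl 7-(methoxymethoxy)-2,2-dimethyl-4-oxochroman-5-yl carbonate | CCOC(=O)Oc1cc(OCOC)cc2OC(C)(C)CC(=O)c12 | intermediate (not isolated)
7 | 7-(methoxymethoxy)-2,2-dimethylchroman-5-ol | COCOc1cc(O)c2CCC(C)(C)Oc2c1 | intermediate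
8 | 7-(methoxymethoxy)-2,2-dimethylchroman-5-yl diethylcarbamate | CCN(CC)C(=O)Oc1cc(OCOC)cc2OC(C)(C)CCc12 | intermediate
9 | 6-lithio-7-(methoxymethoxy)-2,2-dimethylchroman-5-yl diethylcarbamate | [Li]c1c(OCOC)cc2OC(C)(C)CCc2c1OC(=O)N(CC)CC | intermediate (not isolated)
10 | 7-(methoxymethoxy)-2,2-dimethyl-6-(trimethylsilyl)chroman-5-yl diethylcarbamate | CCN(CC)C(=O)Oc1c([Si](C)(C)C)c(OCOC)cc2OC(C)(C)CCc12 | intermediate
11 | 7-(methoxymethoxy)-2,2-dimethyl-6-(trimethylsilyl)chroman-5-ol | COCOc1cc2OC(C)(C)CCc2c(O)c1[Si](C)(C)C | intermediate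
12 | 7-(methoxymethoxy)-2,2-dimethyl-6-(trimethylsilyl)chroman-5-yl trifluoromethanesulfonate | COCOc1cc2OC(C)(C)CCc2c(OS(=O)(=O)C(F)(F)F)c1[Si](C)(C)C | intermediate (key-step precursor)
13 | methyl 3-(4-hydroxyphenyl)propanoate | COC(=O)CCc1ccc(O)cc1 | starting material
14 | 2-methylbut-3-en-2-ol | CC(C)(O)C=C | starting material
15 | methyl 3-[4-hydroxy-3-(3-methylbut-2-en-1-yl)phenyl]propanoate | COC(=O)CCc1ccc(O)c(CC=C(C)C)c1 | intermediate (not isolated)
16 | methyl 3-(2,2-dimethylchroman-6-yl)propanoate | COC(=O)CCc1ccc2OC(C)(C)CCc2c1 | intermediate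
17 | 3-(2,2-dimethylchroman-6-yl)propanoic acid | OC(=O)CCc1ccc2OC(C)(C)CCc2c1 | intermediate (key-step precursor)
18 | 7-(methoxymethoxy)-2,2-dimethylchroman-5,6-yne (C5–C6 aryne) | COCOC1=CC2=C(CCC(C)(C)O2)C#C1 | intermediate (not isolated)
19 | 1-[5-hydroxy-7-(methoxymethoxy)-2,2-dimethylchroman-6-yl]-3-(2,2-dimethylchroman-6-yl)propan-1-one | COCOc1cc2OC(C)(C)CCc2c(O)c1C(=O)CCc1ccc2OC(C)(C)CCc2c1 | intermediate (key-step product)
20 | 1-(5,7-dihydroxy-2,2-dimethylchroman-6-yl)-3-(2,2-dimethylchroman-6-yl)propan-1-one | CC1(C)CCc2cc(CCC(=O)c3c(O)cc4c(c3O)CCC(C)(C)O4)ccc2O1 | target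

Total step count: 11. Longest linear sequence: 9 steps (steps 1–7, 10 and 11); the acid branch is 2 steps (8 and 9).

Steps most likely to fail

Step 10. The C6 aryl anion may be protonated before acyl transfer, stopping at the aryl ester, or the carboxylate may add in part at C6. The fallback sets out from 7 and 17 and returns at 20. Phenol 7 would be alkylated (MOMCl, iPr2NEt, CH2Cl2) to 5,7-bis(methoxymethoxy)-2,2-dimethylchroman F1. Acid 17 would be coupled with N,O-dimethylhydroxylamine hydrochloride (EDC, Et3N, CH2Cl2) to 3-(2,2-dimethylchroman-6-yl)-N-methoxy-N-methylpropanamide F2. Deprotonation of F1 at C6, between its two MOM ethers (n-BuLi, THF, 0 °C), and acylation with F2 should give 1-[5,7-bis(methoxymethoxy)-2,2-dimethylchroman-6-yl]-3-(2,2-dimethylchroman-6-yl)propan-1-one F3. Treatment with 3 M HCl in MeOH at 50 °C would remove both acetals and give 20. This replaces the aryne insertion by directed ortho metalation and Weinreb ketone synthesis.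

Step 8. The prenyl donor may oligomerise, the sequence may stall at the ortho-prenyl phenol, or a second C-alkylation may occur. The fallback sets out from 13 and returns at 16. O-Alkylation with 3-chloro-3-methylbut-1-yne (CuCl2 cat., DBU, MeCN, 0 °C) would give methyl 3-[4-(2-methylbut-3-yn-2-yloxy)phenyl]propanoate F4. Heating in N,N-diethylaniline at 190 °C (aromatic Claisen rearrangement, hydrogen shift and 6π-electrocyclisation) would give methyl 3-(2,2-dimethyl-2H-chromen-6-yl)propanoate F5. Hydrogenation (H2, Pd/C, EtOAc) of the C3–C4 alkene then gives 16.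

Step 6. Hydride attack at the carbamate, shielded by the C6 silyl group and the C4 methylene, may be slow, and forcing it may cause protodesilylation. The fallback sets out from 7 and returns at 12. Addition of 7 to isopropyl isocyanate (Et3N cat., CH2Cl2) would give 7-(methoxymethoxy)-2,2-dimethylchroman-5-yl isopropylcarbamate F6. One-flask C6 silylation (TBSOTf, TMEDA, Et2O to mask N–H; n-BuLi, TMEDA, −78 °C; TMSCl; aq. NaHSO4 work-up) would give 7-(methoxymethoxy)-2,2-dimethyl-6-(trimethylsilyl)chroman-5-yl isopropylcarbamate F7. DBU and Et2NH in MeCN at 40 °C would cleave the carbamate by elimination of isopropyl isocyanate, and PhNTf2 added to the same flask would triflate the phenoxide of 11 without isolation to give 12. The brief contact of the MOM acetal with TBSOTf is the point to watch in this fallback.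

Further compounds

F1 | step 10 | 5,7-bis(methoxymethoxy)-2,2-dimethylchroman | COCOc1cc(OCOC)c2CCC(C)(C)Oc2c1
F2 | step 10 | 3-(2,2-dimethylchroman-6-yl)-N-methoxy-N-methylpropanamide | CON(C)C(=O)CCc1ccc2OC(C)(C)CCc2c1
F3 | step 10 | 1-[5,7-bis(methoxymethoxy)-2,2-dimethylchroman-6-yl]-3-(2,2-dimethylchroman-6-yl)propan-1-one | COCOc1cc2OC(C)(C)CCc2c(OCOC)c1C(=O)CCc1ccc2OC(C)(C)CCc2c1
F4 | step 8 | methyl 3-[4-(2-methylbut-3-yn-2-yloxy)phenyl]propanoate | COC(=O)CCc1ccc(OC(C)(C)C#C)cc1
F5 | step 8 | methyl 3-(2,2-dimethyl-2H-chromen-6-yl)propanoate | COC(=O)CCc1ccc2OC(C)(C)C=Cc2c1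
F6 | step 6 | 7-(methoxymethoxy)-2,2-dimethylchroman-5-yl isopropylcarbamate | CC(C)NC(=O)Oc1cc(OCOC)cc2OC(C)(C)CCc12
F7 | step 6 | 7-(methoxymethoxy)-2,2-dimethyl-6-(trimethylsilyl)chroman-5-yl isopropylcarbamate | CC(C)NC(=O)Oc1c([Si](C)(C)C)c(OCOC)cc2OC(C)(C)CCc12
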